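The oxolane of neoolivil has a C2 axis through O1 and the C3–C4 midpoint. Both benzylic carbons (C2, C5) lie para to free phenols, so each is a latent p-quinone methide and O1 is formally one molecule of water. Everything rests on the O1–C2 disconnection. The key step dehydrogenates an acyclic, C2-symmetric dibenzylbutane bisphenol to a bis-quinone methide. Water adds at one terminus and the ring closes by oxa-1,6-addition at the other. This forms both C–O bonds and both benzylic stereocentres under relay from C3/C4. Those two centres arise together in one auxiliary-controlled oxidative enolate homocoupling. The precursor is the 9,9'-bis-silyl ether of (8S,8'S)-secoisolariciresinol.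

Key step: step 5

Remark: lignan locants (C7/C7' benzylic, C8/C8' methine, C9/C9' oxymethylene) are used for the open-chain compounds and correspond to C2/C5, C3/C4 and the CH2O groups of the oxolane. The E/Z geometry of the exocyclic C=C bonds of 10 and 11 is left undefined because it vanishes on rearomatisation.

Step 1
Reactants: 1 3-(4-hydroxy-3-methoxyphenyl)propanoic acid (dihydroferulic acid); 2 (R)-4-isopropyl-1,3-oxazolidin-2-one
Product: 4 (R)-4-isopropyl-3-[3-(3-methoxy-4-pivaloyloxyphenyl)propanoyl]-1,3-oxazolidin-2-one, via 3-(3-methoxy-4-pivaloyloxyphenyl)propanoic pivalic anhydride 3 (not isolated)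
Conditions: PivCl (2.1 equiv), Et3N, THF, −20 °C → rt; then LiCl, 2, rt
Reagents that add atoms: pivaloyl chloride, CC(C)(C)C(=O)Cl
Why: Mixed-anhydride N-acylation of an oxazolidinone (LiCl/Et3N variant), in which pivaloyl chloride activates the carboxyl group and at the same time caps the phenol as the hindered aryl pivalate, and the oxazolidinone attacks the less hindered carbonyl of 3; no new stereocentre is formed.

Step 2
Reactants: 4 (R)-4-isopropyl-3-[3-(3-methoxy-4-pivaloyloxyphenyl)propanoyl]-1,3-oxazolidin-2-one (two molecules)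
Product: 6 (2S,3S)-1,4-bis[(R)-4-isopropyl-2-oxo-1,3-oxazolidin-3-yl]-2,3-bis(3-methoxy-4-pivaloyloxybenzyl)butane-1,4-dione, via lithium (Z)-enolate of the imide 5 (not isolated)
Conditions: LDA, THF, −78 °C; then TiCl4, −78 → 0 °C
Reagents that add atoms: none
Why: Oxidative enolate homocoupling, in which one-electron oxidation of the chelated (Z)-enolate by Ti(IV) joins two α-carbons, each on the face opposite its isopropyl group (the facial sense of Evans alkylations), so the (R)-auxiliary should set C8 and C8' together as S,S.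

Step 3
Reactants: 6 (2S,3S)-bis-imide dimer
Product: 7 (8S,8'S)-secoisolariciresinol, (2S,3S)-2,3-bis(4-hydroxy-3-methoxybenzyl)butane-1,4-diol
Conditions: LiAlH4, THF, 0 °C → rt
Reagents that add atoms: none
Why: Hydride reduction of the exocyclic imide carbonyls and of the aryl esters releases both primary alcohols, both phenols and the auxiliary in one operation, and C8/C8' are untouched because reduction is faster than enolisation.

Step 4
Reactants: 7 (8S,8'S)-secoisolariciresinol
Product: 9 (2S,3S)-1,4-bis(tert-butyldiphenylsilyloxy)-2,3-bis(4-hydroxy-3-methoxybenzyl)butane, via tetrakis-TBDPS ether of secoisolariciresinol 8 (not isolated)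
Conditions: TBDPSCl (4.4 equiv), imidazole, DMF, rt; then H2O, Cs2CO3 (cat.), rt
Reagents that add atoms: tert-butyldiphenylsilyl chloride, CC(C)(C)[Si](Cl)(c1ccccc1)c1ccccc1
Why: Exhaustive silylation followed by base-catalysed hydrolysis of aryl silyl ethers, which are cleaved far faster than alkyl silyl ethers because phenoxide is the better leaving group, leaves only the two primary TBDPS ethers; no stereocentre is affected.

Step 5
Reactants: 9 (2S,3S)-1,4-bis(tert-butyldiphenylsilyloxy)-2,3-bis(4-hydroxy-3-methoxybenzyl)butane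
Product: 12 (2R,3S,4S,5R)-3,4-bis[(tert-butyldiphenylsilyloxy)methyl]-2,5-bis(4-hydroxy-3-methoxyphenyl)oxolane, via (2S,3S)-bis(p-quinone methide) 10 (not isolated), via (2S,3S,4R)-hydroxy quinone methide 11 (not isolated)
Conditions: Ag2O (excess), CH2Cl2 (high dilution), rt, dark; filter; H2O–acetone, rt; then CSA (cat.), CH2Cl2, 0 °C
Reagents that add atoms: water, O
Why: Mechanism: Ag2O dehydrogenates both 4-alkylguaiacol units of 9 to the C2-symmetric bis(p-quinone methide) 10, water adds 1,6 to one of its two homotopic benzylic carbons to give 11, and the new benzylic hydroxyl adds 1,6 to the remaining quinone methide carbon, both additions being driven by rearomatisation. The closest known reaction types are the Ag2O oxidation of 4-alkyl-2-methoxyphenols to p-quinone methides and the stitching by water of 8–8'-coupled bis-quinone methides from γ-acylated monolignols into 2,5-diaryloxolanes. The oxolane closes in the 5-exo-trig mode, since the C=C bond that is consumed lies outside the new ring. The centre formed in the closure is controlled by C4 and C3 (set in step 2), the aryl group taking the pseudo-equatorial position trans to the adjacent CH2OTBDPS group in an envelope transition state; the centre formed by water addition is expected to arise with little facial bias and is corrected under thermodynamic control, because p-hydroxybenzyl C–O bonds ionise reversibly with catalytic acid and epimers as well as any doubly hydrated 1,4-diol should drain into the all-trans (2R,3S,4S,5R) isomer. The step needs O1 rather than the C9/C9' oxygens (which would give furofuran-type rings) or the aryl carbons as nucleophile, secured by the bulky non-participating TBDPS ethers and by the neutral hydration stage, and it needs the carbinol of 11 to escape oxidation, secured by filtering off the oxidant before water is admitted. Site selectivity is not required because of the C2 axis, and loss of C8/C8' by tautomerisation to a styrene is slowed by A1,3 strain, which holds each C8–H bond in the plane of its quinone methide.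

Step 6
Reactants: 12 bis-TBDPS ether of neoolivil
Product: 13 (+)-neoolivil, (2R,3S,4S,5R)-2,5-bis(4-hydroxy-3-methoxyphenyl)-3,4-bis(hydroxymethyl)oxolane
Conditions: TBAF, AcOH, THF, 0 °C → rt
Reagents that add atoms: none
Why: Fluoride-induced desilylation driven by Si–F bond formation, in which the acetic acid buffer avoids both strong base and the acid that would ionise the p-hydroxybenzyl ether bonds, so the four stereocentres stay as set.

Compound list
1 | 3-(4-hydroxy-3-methoxyphenyl)propanoic acid | COc1cc(CCC(=O)O)ccc1O | starting material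
2 | (R)-4-isopropyl-1,3-oxazolidin-2-one | CC(C)[C@@H]1COC(=O)N1 | starting material
3 | 3-(3-methoxy-4-pivaloyloxyphenyl)propanoic pivalic anhydride | COc1cc(CCC(=O)OC(=O)C(C)(C)C)ccc1OC(=O)C(C)(C)C | intermediate
4 | (R)-4-isopropyl-3-[3-(3-methoxy-4-pivaloyloxyphenyl)propanoyl]-1,3-oxazolidin-2-one | CC(C)[C@@H]1COC(=O)N1C(=O)CCc1ccc(OC(=O)C(C)(C)C)c(OC)c1 | intermediate
5 | lithium (Z)-enolate of 4 | [Li+].[O-]/C(=C\Cc1ccc(OC(=O)C(C)(C)C)c(OC)c1)N1[C@H](C(C)C)COC1=O | intermediate
6 | (2S,3S)-1,4-bis[(R)-4-isopropyl-2-oxo-1,3-oxazolidin-3-yl]-2,3-bis(3-methoxy-4-pivaloyloxybenzyl)butane-1,4-dione | O=C(N1[C@H](C(C)C)COC1=O)[C@@H](Cc1ccc(OC(=O)C(C)(C)C)c(OC)c1)[C@H](Cc1ccc(OC(=O)C(C)(C)C)c(OC)c1)C(=O)N1[C@H](C(C)C)COC1=O | intermediate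
7 | (8S,8'S)-secoisolariciresinol | OC[C@@H](Cc1ccc(O)c(OC)c1)[C@H](Cc1ccc(O)c(OC)c1)CO | intermediate
8 | tetrakis-TBDPS ether of (8S,8'S)-secoisolariciresinol | CC(C)(C)[Si](c1ccccc1)(c1ccccc1)OC[C@@H](Cc1ccc(O[Si](c2ccccc2)(c2ccccc2)C(C)(C)C)c(OC)c1)[C@H](Cc1ccc(O[Si](c2ccccc2)(c2ccccc2)C(C)(C)C)c(OC)c1)CO[Si](c1ccccc1)(c1ccccc1)C(C)(C)C | intermediate
9 | (2S,3S)-1,4-bis(tert-butyldiphenylsilyloxy)-2,3-bis(4-hydroxy-3-methoxybenzyl)butane | CC(C)(C)[Si](c1ccccc1)(c1ccccc1)OC[C@@H](Cc1ccc(O)c(OC)c1)[C@H](Cc1ccc(O)c(OC)c1)CO[Si](c1ccccc1)(c1ccccc1)C(C)(C)C | intermediate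
10 | 4,4'-[(2S,3S)-2,3-bis(tert-butyldiphenylsilyloxymethyl)butane-1,4-diylidene]bis(2-methoxycyclohexa-2,5-dien-1-one) | COC1=CC(=C[C@H](CO[Si](c2ccccc2)(c2ccccc2)C(C)(C)C)[C@@H](CO[Si](c2ccccc2)(c2ccccc2)C(C)(C)C)C=C2C=CC(=O)C(OC)=C2)C=CC1=O | intermediate
11 | 4-[(2S,3S,4R)-2,3-bis(tert-butyldiphenylsilyloxymethyl)-4-hydroxy-4-(4-hydroxy-3-methoxyphenyl)butylidene]-2-methoxycyclohexa-2,5-dien-1-one | COC1=CC(=C[C@H](CO[Si](c2ccccc2)(c2ccccc2)C(C)(C)C)[C@@H](CO[Si](c2ccccc2)(c2ccccc2)C(C)(C)C)[C@@H](O)c2ccc(O)c(OC)c2)C=CC1=O | intermediate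
12 | (2R,3S,4S,5R)-3,4-bis[(tert-butyldiphenylsilyloxy)methyl]-2,5-bis(4-hydroxy-3-methoxyphenyl)oxolane | COc1cc([C@@H]2O[C@@H](c3ccc(O)c(OC)c3)[C@H](CO[Si](c3ccccc3)(c3ccccc3)C(C)(C)C)[C@H]2CO[Si](c4ccccc4)(c4ccccc4)C(C)(C)C)ccc1O | intermediate
13 | (+)-neoolivil | COc1cc([C@@H]2O[C@@H](c3ccc(O)c(OC)c3)[C@H](CO)[C@H]2CO)ccc1O | target

Total step count: 6. Longest linear sequence: 6 steps (1 → 4 → 6 → 7 → 9 → 12 → 13).

Steps most likely to fail

Step 5.
- **What may go wrong:** The quinone methides may tautomerise to styrenes, which erases C8/C8'. Intermolecular phenol–quinone methide addition may compete during the double dehydrogenation. In the acid stage, the benzylic epimers may converge incompletely, or a Friedel–Crafts closure may give an aryltetralin.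
- **Fallback (from 9, back at 12):** The free bis-quinone methide is avoided.
  - Exhaustive benzylic oxidation of 9 with DDQ in aqueous dioxane should give the (2S,3S)-1,4-diaryl-1,4-diketone F1.
  - Reagent-controlled Corey–Bakshi–Shibata reduction follows (Me-CBS in the enantiomer that leads to the 1R,4R carbinols, excess BH3·SMe2, aryl as the large group). It should give the (1R,2S,3S,4R)-1,4-diol F2.
  - Cyclodehydration of F2 with catalytic CSA in CH2Cl2 then gives 12. One carbinol keeps its configuration as the nucleophile, while the other ionises and recloses trans.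

Step 2.
- **What may go wrong:** The enolate may be protonated or chlorinated instead of coupling. Facial control may also erode, so that the R,S (meso-type) dimer forms alongside the S,S dimer.
- **Fallback (from 4, back at 7):** The C8–C8' bond and the second benzyl group are installed by two polar alkylations.
  - Evans alkylation of 4 (NaHMDS, tert-butyl bromoacetate) should give the (S)-succinate imide F3.
  - Imide-selective LiBH4 reduction gives the hydroxy tert-butyl ester F4, and TFA closes it to the (S)-β-benzylbutyrolactone F5.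
  - Commercial creosol is pivaloylated to 2-methoxy-4-methylphenyl pivalate F6. NBS/AIBN then brominates it to 4-(bromomethyl)-2-methoxyphenyl pivalate F7.
  - The lithium enolate of F5 is benzylated with F7 anti to the C4 substituent. This gives the trans-(3S,4S)-dibenzylbutyrolactone F8.
  - LiAlH4 takes F8 to 7.

Step 1.
- **What may go wrong:** The free phenol may be acylated by the mixed anhydride of another molecule, which leads to oligoesters. Excess acid chloride may also N-pivaloylate the auxiliary.
- **Fallback (from 1, back at 4):** Protection and activation are separated.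
  - Schotten–Baumann pivaloylation of 1 (PivCl, aq NaOH) should give 3-(3-methoxy-4-pivaloyloxyphenyl)propanoic acid F9.
  - Oxalyl chloride with catalytic DMF converts F9 into the acid chloride F10.
  - F10 acylates N-lithiated 2 (n-BuLi, THF, −78 °C) to give 4.

Further compounds
F1 | step 5 | (2S,3S)-2,3-bis(tert-butyldiphenylsilyloxymethyl)-1,4-bis(4-hydroxy-3-methoxyphenyl)butane-1,4-dione | COc1cc(C(=O)[C@H](CO[Si](c2ccccc2)(c2ccccc2)C(C)(C)C)[C@@H](CO[Si](c2ccccc2)(c2ccccc2)C(C)(C)C)C(=O)c2ccc(O)c(OC)c2)ccc1O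
F2 | step 5 | (1R,2S,3S,4R)-2,3-bis(tert-butyldiphenylsilyloxymethyl)-1,4-bis(4-hydroxy-3-methoxyphenyl)butane-1,4-diol | COc1cc([C@H](O)[C@H](CO[Si](c2ccccc2)(c2ccccc2)C(C)(C)C)[C@@H](CO[Si](c2ccccc2)(c2ccccc2)C(C)(C)C)[C@@H](O)c2ccc(O)c(OC)c2)ccc1O
F3 | step 2 | tert-butyl (S)-3-[(R)-4-isopropyl-2-oxo-1,3-oxazolidine-3-carbonyl]-4-(3-methoxy-4-pivaloyloxyphenyl)butanoate | CC(C)[C@@H]1COC(=O)N1C(=O)[C@@H](Cc1ccc(OC(=O)C(C)(C)C)c(OC)c1)CC(=O)OC(C)(C)C
F4 | step 2 | tert-butyl (S)-3-(hydroxymethyl)-4-(3-methoxy-4-pivaloyloxyphenyl)butanoate | OC[C@@H](Cc1ccc(OC(=O)C(C)(C)C)c(OC)c1)CC(=O)OC(C)(C)C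
F5 | step 2 | (S)-4-(3-methoxy-4-pivaloyloxybenzyl)dihydrofuran-2(3H)-one | O=C1C[C@H](Cc2ccc(OC(=O)C(C)(C)C)c(OC)c2)CO1
F6 | step 2 | 2-methoxy-4-methylphenyl pivalate | Cc1ccc(OC(=O)C(C)(C)C)c(OC)c1
F7 | step 2 | 4-(bromomethyl)-2-methoxyphenyl pivalate | BrCc1ccc(OC(=O)C(C)(C)C)c(OC)c1
F8 | step 2 | (3S,4S)-3,4-bis(3-methoxy-4-pivaloyloxybenzyl)dihydrofuran-2(3H)-one | O=C1OC[C@@H](Cc2ccc(OC(=O)C(C)(C)C)c(OC)c2)[C@@H]1Cc3ccc(OC(=O)C(C)(C)C)c(OC)c3
F9 | step 1 | 3-(3-methoxy-4-pivaloyloxyphenyl)propanoic acid | COc1cc(CCC(=O)O)ccc1OC(=O)C(C)(C)C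
F10 | step 1 | 3-(3-methoxy-4-pivaloyloxyphenyl)propanoyl chloride | COc1cc(CCC(=O)Cl)ccc1OC(=O)C(C)(C)C
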